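**Numbering used.** Germacrane numbering: ring C1–C10; C11–C13 form the lactone arm on C7 (C12 carbonyl, C13 methylene); C14 is the methyl on C10, C15 the methyl on C4. Compounds are numbered 1–44 in the order of the steps; 44 is the target.

## Analysis of the target

Compound 44 is a germacranolide: a ten-membered carbocycle (C1–C10) trans-fused at C6/C7 to an α-methylene-γ-butyrolactone (O6–C12, C11=C13). The ring holds two trisubstituted alkenes of opposite geometry, Z-C1=C10 (C14 on C10) and E-C4=C5 (C15 on C4). There are five stereocentres: C2 (R, acetate), C6 (R, lactone oxygen), C7 (S), C8 (R, angelate) and C9 (R, acetate). C7, C8 and C9 are contiguous: O8 and O9 are syn in the extended chain, the C6 branch on C7 is anti to O8, and H6/H7 are anti (trans-lactone). C2 is remote and sits across the Z-alkene from C9. The sensitive groups are the exocyclic methylene lactone (a Michael acceptor), the angelate (it isomerises easily to the tiglate), three allylic C–O bonds (C2, C6, C9) on a 1(10),4-diene that cyclises transannularly under acid, and vicinal acyloxy groups at C8/C9 that can migrate. The synthesis is hard because a strained medium ring with two geometrically defined trisubstituted alkenes must be closed while three different esters on neighbouring oxygens are kept apart. The strategy rests on one feature: C6 is a carbinol on C5 of the E-C4=C5 alkene and C15 is cis to C6. That is the pattern left by syn addition of an aldehyde carbon (C6) and a methyl group (C15) across a terminal C4≡C5 alkyne, so C5–C6 and C4–C15 can be made in the ring-closing event.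

## Retrosynthetic reasoning

**Esters (44 ⇒ 43 ⇒ 42 ⇒ 39 + 40).** The two acetate C–O bonds and the angelate C–O bond are cut first, because enolisable esters tolerate neither the lactone enolate chemistry nor the organometallic steps. The angelate from 40 is put on O8 while O2 and O9 are still silylated (42), and the acetates come last (43 to 44). In this order no free hydroxyl ever sits next to an acetate under basic, heated conditions, which limits 1,2-acyl migration.

**Methylene group (38 ⇒ 35).** C11=C13 is cut to the saturated lactone 35. Aminomethylation of the lactone enolate and elimination must come before any other ester is present.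

**Lactone (35 ⇒ 34).** Cutting O6–C12 gives hydroxy ester 34, in which C6 is a free allylic carbinol next to the C12 ester. The forward reaction is a simple lactonisation with retention at C6.

**Ring closure (34 ⇒ 30 + 31).** C5–C6 and C4–C15 are cut together. This is where the ring is opened, because one metal-mediated event can then make the ring, the E-alkene, the C15 methyl and the C6 carbinol from an aldehyde, a terminal alkyne and dimethylzinc 31. The forward reaction must join C6 to the alkyne terminus C5 (endo), deliver methyl to C4 syn to C6, and choose the 6R face of the aldehyde.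

**Aldehyde (30 ⇒ 28).** The C6 aldehyde has an epimerisable α-centre (C7) and a β-alkoxy group, so it is unveiled last, by oxidative cleavage of the vinyl group of 28.

**Fragment union (28 ⇒ 27 ⇒ 26 ⇒ 10 + 23).** The chain is cut at C9–C10. This divides it into two pieces of similar size, lets iodide 10 carry the Z-geometry in from a small molecule, and sets C9 by chelation to the O8 ether of aldehyde 23. It also means that no hydride reagent is needed once the C12 ester exists. Building the trisubstituted alkene on the chain would need reduction of a C2 carboxyl derivative, which the C12 ester would not survive.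

**C7 (23 ⇒ 21 ⇒ 18 + 19).** The C9 aldehyde of 23 comes from the terminal acetonide of 21. C6–C7 is cut back to enoate 18 and vinylmagnesium bromide 19. The copper-mediated conjugate addition anti to the γ-oxygen sets C7 relative to C8, and the vinyl group is the latent C6 aldehyde.

**C8 from the chiral pool (18 ⇒ 15 + 16 ⇒ 14 ⇒ 12 ⇒ 11).** C7=C11 is cut by a Wittig disconnection to ylide 16 and alcohol 15. Compound 15 comes from diethyl D-tartrate 11 in three steps, since its C2 symmetry allows one oxygen to be turned into the PMB ether without a selectivity problem. Only one tartrate centre (C8) reaches the target. The second carbinol carbon serves, inside the acetonide, as the latent C9 aldehyde.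

**Iodide (10 ⇒ 8 ⇒ 7 ⇒ 4 + 5 ⇒ 3 ⇒ 1).** C2–C3 is cut to enal 4 and allenylboronate 5 (catalytic asymmetric propargylation sets C2). The Z-iodoalkene comes from directed hydroalumination–iodination of butynol 1.

## Alternatives that were turned down

**Alternative 1:** ring contraction by a [2,3]-Wittig shift. The bond cut is C7–C8. Going backwards, O8 is tied to C13, which expands the carbocycle to the 13-membered cyclic α-allyloxy enone A1. Forward, LiN(iPr)2 at low temperature removes a C8 proton of A1, and the enolate rearranges to A2: C7–C8 forms, O–C13 breaks, C11=C13 appears and the ring contracts to ten members.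
- For it: the medium ring comes from a larger, easier ring; the exocyclic methylene needs no separate step, a point on which it is stronger than the chosen route; C7 and C8 are set together.
- Against it: deprotonation must take place at C8 and not at the vinylogous C14 methyl of the enone. The C7/C8 relationship depends on enolate and alkene geometry in a flexible 13-membered ring (the C7=C11 geometry of A1 would have to be matched to it). A [1,2]-shift competes. Afterwards A2 still needs a stereoselective C9 ketone reduction, oxidation of C12 from the alcohol to the acid level and lactonisation. A1 itself needs a macrocyclisation.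
- Comparison: the chosen route offers in its place an alkene geometry fixed by mechanism (syn addition), C12 already at the ester level, and a shorter sequence after the ring is closed.

**Alternative 2:** Nozaki–Hiyama–Kishi closure at C9–C10. The bond cut is C9–C10. The precursor A3 is the acyclic Z-alkenyl iodide with a C9 aldehyde, the lactone and the C2 acetate already in place. Forward, CrCl2 with catalytic NiCl2 turns the iodide into an alkenylchromium species that adds to the aldehyde and gives A4.
- For it: this ring closure has ample precedent in medium and large rings and tolerates esters and lactones, so on reliability of the cyclisation it is stronger than the chosen key step, and little remains to be done after it.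
- Against it: C9 is created in the ring closure next to the O8 ether without chelation, and the Felkin preference points to the 8,9-anti epimer, not the syn one needed. The E-C4=C5 alkene, C15 and C6 must all be made beforehand by separate stereocontrolled steps. The methylene lactone of A3 has to pass through divalent chromium.
- Comparison: the chosen route makes the second trisubstituted alkene and C6 in the closure itself and sets C9 earlier under chelation control. The Nozaki–Hiyama–Kishi reaction is kept in reserve as a fallback at C5–C6.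

**Alternative 3:** Grob fragmentation. Going backwards, C4 and C9 are joined across the ring, which gives the trans-decalin A5 with a tertiary C9 alcohol and an equatorial C5 mesylate. Forward, KOtBu forms the alkoxide, the antiperiplanar C4–C9 bond breaks, the mesylate leaves, and A6 results with the C9 ketone and the E-C4=C5 alkene.
- For it: no medium ring has to be closed, the stereocentres are set on rigid chairs, and the fragmentation is stereospecific. On certainty of ring formation and alkene geometry it is at least as strong as the chosen route.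
- Against it: A5 carries a quaternary C4, a tertiary carbinol and five further stereocentres, and is a long synthesis in itself. A6 then needs a face-selective C9 reduction in a flexible ring next to a Z-enone that can isomerise, oxidation of the two-carbon arm to the acid, lactonisation, methylenation and several protecting-group exchanges.
- Comparison: the chosen route is convergent and reaches the ring in far fewer steps, with C9 and C12 already in their final oxidation states.

Key step: step 16

Assumption: the (R)-configured binaphthyl phosphoric acid is taken to deliver the propargyl group to the Re face of enal 4, as it does with other conjugated aldehydes; if the sense were the opposite, its enantiomer would be used in step 3.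

## Route

Step 1
Reactants: 1 but-2-yn-1-ol
Product: 3 (2Z)-3-iodobut-2-en-1-ol, via cyclic alkenylalanate 2 (not isolated)
Conditions: NaAlH2(OCH2CH2OCH3)2, THF, 0 °C to rt; then N-iodosuccinimide, −78 °C
Reagents that add atoms: N-iodosuccinimide, O=C1CCC(=O)N1I
Why: Hydroxyl-directed trans-hydroalumination puts aluminium on the distal alkyne carbon (C10) inside a five-membered alanate, and iodination with retention gives the Z-iodoalkene with iodine cis to the carbinol carbon, the geometry needed for C1=C10.

Step 2
Reactants: 3 (2Z)-3-iodobut-2-en-1-ol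
Product: 4 (2Z)-3-iodobut-2-enal
Conditions: MnO2, CH2Cl2, rt; used crude
Reagents that add atoms: none
Why: Allylic oxidation on the MnO2 surface is neutral and should leave the Z-geometry and the carbon–iodine bond untouched.

Step 3
Reactants: 4 (2Z)-3-iodobut-2-enal; 5 allenylboronic acid pinacol ester
Product: 7 (4R,5Z)-6-iodohept-5-en-1-yn-4-ol, via pinacol borate ester 6 (not isolated)
Conditions: (R)-3,3'-bis(2,4,6-triisopropylphenyl)-1,1'-binaphthyl-2,2'-diyl hydrogen phosphate (5 mol%), 4 Å molecular sieves, toluene, −20 °C; aqueous work-up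
Reagents that add atoms: none
Why: Chiral Brønsted acid-catalysed propargylboration: the allenylboronate reacts through a six-membered chair transition state (allenyl to propargyl transposition) while the phosphate bridges a boronate oxygen and the formyl hydrogen and shields the Si face. Re-face attack should give the 2R carbinol (C2).

Step 4
Reactants: 7 (4R,5Z)-6-iodohept-5-en-1-yn-4-ol
Product: 8 tert-butyl{[(4R,5Z)-6-iodohept-5-en-1-yn-4-yl]oxy}dimethylsilane
Conditions: tBuMe2SiCl, imidazole, DMF, rt
Reagents that add atoms: tert-butyldimethylsilyl chloride, CC(C)(C)[Si](C)(C)Cl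
Why: Standard silylation of a secondary alcohol; the silyl ether survives all steps up to the end game.

Step 5
Reactants: 8 tert-butyl{[(4R,5Z)-6-iodohept-5-en-1-yn-4-yl]oxy}dimethylsilane
Product: 10 tert-butyl{[(4R,5Z)-6-iodo-1-(trimethylsilyl)hept-5-en-1-yn-4-yl]oxy}dimethylsilane, via alkynylmagnesium bromide 9 (not isolated)
Conditions: EtMgBr, THF, 0 °C to rt; then Me3SiCl
Reagents that add atoms: chlorotrimethylsilane, C[Si](C)(C)Cl
Why: The acidic alkyne hydrogen would quench the alkenyllithium of step 12, so it is replaced by silicon. The Grignard base deprotonates the alkyne but does not exchange with the alkenyl iodide under these conditions.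

Step 6
Reactants: 11 diethyl D-tartrate
Product: 12 diethyl (4S,5S)-2-(4-methoxyphenyl)-1,3-dioxolane-4,5-dicarboxylate
Conditions: 4-MeOC6H4CH(OMe)2, camphorsulfonic acid (cat.), toluene, reflux with removal of MeOH
Reagents that add atoms: 4-methoxybenzaldehyde dimethyl acetal, COc1ccc(C(OC)OC)cc1
Why: Acid-catalysed transacetalisation; because the diol is C2-symmetric the acetal carbon is not a stereocentre and one compound results.

Step 7
Reactants: 12 diethyl (4S,5S)-2-(4-methoxyphenyl)-1,3-dioxolane-4,5-dicarboxylate
Product: 14 (2R,3R)-2-[(4-methoxybenzyl)oxy]butane-1,3,4-triol, via acetal diol 13 (not isolated)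
Conditions: iBu2AlH (excess), CH2Cl2, −78 °C to rt
Reagents that add atoms: none
Why: The hydride reduces both esters and then opens the anisylidene acetal reductively through its oxocarbenium ion. Either C–O bond gives the same mono-PMB ether because of the C2 symmetry, so O8 and O9 are told apart without a selectivity issue.

Step 8
Reactants: 14 (2R,3R)-2-[(4-methoxybenzyl)oxy]butane-1,3,4-triol
Product: 15 (2R)-2-[(4R)-2,2-dimethyl-1,3-dioxolan-4-yl]-2-[(4-methoxybenzyl)oxy]ethan-1-ol
Conditions: Me2C(OMe)2, pyridinium p-toluenesulfonate (cat.), acetone, rt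
Reagents that add atoms: 2,2-dimethoxypropane, COC(C)(C)OC
Why: Under thermodynamic control the acetonide forms on the terminal 1,2-diol (five-membered dioxolane) and not across the 1,3-diol, which leaves free the primary hydroxyl next to the PMB ether.

Step 9
Reactants: 15 (2R)-2-[(4R)-2,2-dimethyl-1,3-dioxolan-4-yl]-2-[(4-methoxybenzyl)oxy]ethan-1-ol; 16 methyl (triphenylphosphoranylidene)acetate
Product: 18 methyl (2E,4R)-4-[(4R)-2,2-dimethyl-1,3-dioxolan-4-yl]-4-[(4-methoxybenzyl)oxy]but-2-enoate, via α-alkoxy aldehyde 17 (not isolated)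
Conditions: TEMPO (cat.), PhI(OAc)2, CH2Cl2, rt; then 16, rt
Reagents that add atoms: none
Why: Oxoammonium oxidation of the primary alcohol followed by Wittig olefination in the same flask, so the epimerisable α-alkoxy aldehyde is never isolated. The stabilised ylide gives the E-enoate.

Step 10
Reactants: 18 methyl (2E,4R)-4-[(4R)-2,2-dimethyl-1,3-dioxolan-4-yl]-4-[(4-methoxybenzyl)oxy]but-2-enoate; 19 vinylmagnesium bromide
Product: 21 methyl (3S)-3-{(R)-[(4R)-2,2-dimethyl-1,3-dioxolan-4-yl][(4-methoxybenzyl)oxy]methyl}pent-4-enoate, via silyl ketene acetal 20 (not isolated)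
Conditions: CuI, Me3SiCl, THF, −78 °C; then aq. NH4Cl
Reagents that add atoms: none
Why: Silyl-accelerated conjugate addition of the vinyl cuprate to a γ-alkoxy enoate: the enoate reacts through the conformer with the γ-hydrogen in the alkene plane (allylic strain) and the cuprate enters opposite the γ-C–O bond. This gives the 7,8-anti relationship (C7) and installs the latent C6 aldehyde.

Step 11
Reactants: 21 methyl (3S)-3-{(R)-[(4R)-2,2-dimethyl-1,3-dioxolan-4-yl][(4-methoxybenzyl)oxy]methyl}pent-4-enoate
Product: 23 methyl (3S)-3-{(1R)-1-[(4-methoxybenzyl)oxy]-2-oxoethyl}pent-4-enoate, via terminal diol 22 (not isolated)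
Conditions: H5IO6, EtOAc, rt; used crude
Reagents that add atoms: none
Why: Periodic acid hydrolyses the terminal acetonide and cleaves the glycol in one flask, which gives the C9 aldehyde. The diol is consumed as it forms and cannot lactonise onto the ester; the PMB ether, ester and vinyl group are inert.

Step 12
Reactants: 10 tert-butyl{[(4R,5Z)-6-iodo-1-(trimethylsilyl)hept-5-en-1-yn-4-yl]oxy}dimethylsilane; 23 methyl (3S)-3-{(1R)-1-[(4-methoxybenzyl)oxy]-2-oxoethyl}pent-4-enoate
Product: 26 methyl (3S,4R,5R,6Z,8R)-8-[(tert-butyldimethylsilyl)oxy]-3-ethenyl-5-hydroxy-4-[(4-methoxybenzyl)oxy]-6-methyl-11-(trimethylsilyl)undec-6-en-10-ynoate, via alkenyllithium 24 (not isolated), via alkenylmagnesium bromide 25 (not isolated)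
Conditions: 10, tBuLi (2 equiv), Et2O, −78 °C; MgBr2·OEt2; then 23 precomplexed with MgBr2·OEt2 in CH2Cl2, −78 °C; aq. NH4Cl at −78 °C
Reagents that add atoms: none
Why: Iodine–lithium exchange and transmetalation to magnesium go with retention of the Z-geometry. In the addition, magnesium bridges the aldehyde oxygen and the O8 ether (Cram chelate), and the alkenyl group attacks the face away from the C7 branch, which gives the 8,9-syn (9R) alcohol. The ester is not touched at −78 °C.

Step 13
Reactants: 26 methyl (3S,4R,5R,6Z,8R)-8-[(tert-butyldimethylsilyl)oxy]-3-ethenyl-5-hydroxy-4-[(4-methoxybenzyl)oxy]-6-methyl-11-(trimethylsilyl)undec-6-en-10-ynoate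
Product: 27 methyl (3S,4R,5R,6Z,8R)-5,8-bis[(tert-butyldimethylsilyl)oxy]-3-ethenyl-4-[(4-methoxybenzyl)oxy]-6-methyl-11-(trimethylsilyl)undec-6-en-10-ynoate
Conditions: tBuMe2SiOTf, 2,6-lutidine, CH2Cl2, −78 to 0 °C
Reagents that add atoms: tert-butyldimethylsilyl triflate, CC(C)(C)[Si](C)(C)OS(=O)(=O)C(F)(F)F
Why: The silyl triflate silylates the hindered allylic C9 hydroxyl and removes the risk that O9 lactonises onto the C12 ester.

Step 14
Reactants: 27 methyl (3S,4R,5R,6Z,8R)-5,8-bis[(tert-butyldimethylsilyl)oxy]-3-ethenyl-4-[(4-methoxybenzyl)oxy]-6-methyl-11-(trimethylsilyl)undec-6-en-10-ynoate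
Product: 28 methyl (3S,4R,5R,6Z,8R)-5,8-bis[(tert-butyldimethylsilyl)oxy]-3-ethenyl-4-[(4-methoxybenzyl)oxy]-6-methylundec-6-en-10-ynoate
Conditions: K2CO3, MeOH, rt
Reagents that add atoms: none
Why: Methanolysis cleaves only the alkynyl C–Si bond; the silyl ethers stay, and the ester is already a methyl ester, so exchange with the solvent changes nothing.

Step 15
Reactants: 28 methyl (3S,4R,5R,6Z,8R)-5,8-bis[(tert-butyldimethylsilyl)oxy]-3-ethenyl-4-[(4-methoxybenzyl)oxy]-6-methylundec-6-en-10-ynoate
Product: 30 methyl (3R,4R,5R,6Z,8R)-5,8-bis[(tert-butyldimethylsilyl)oxy]-3-formyl-4-[(4-methoxybenzyl)oxy]-6-methylundec-6-en-10-ynoate, via vicinal diol 29 (not isolated)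
Conditions: OsO4 (cat.), NaIO4, 2,6-lutidine, dioxane–H2O, rt; used at once
Reagents that add atoms: osmium tetroxide, O=[Os](=O)(=O)=O (oxygen donor, kept in turnover by sodium periodate, [Na+].[O-][I](=O)(=O)=O)
Why: Lemieux–Johnson cleavage: the unhindered monosubstituted alkene should be osmylated in preference to the trisubstituted Z-alkene, which is shielded and inductively deactivated by two allylic silyloxy groups, and to the alkyne. Periodate in the same flask cleaves the diol before it can lactonise.

Step 16
Reactants: 30 methyl (3R,4R,5R,6Z,8R)-5,8-bis[(tert-butyldimethylsilyl)oxy]-3-formyl-4-[(4-methoxybenzyl)oxy]-6-methylundec-6-en-10-ynoate; 31 dimethylzinc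
Product: 34 methyl [(1S,2R,3E,6R,7Z,9R,10R)-6,9-bis[(tert-butyldimethylsilyl)oxy]-2-hydroxy-10-[(4-methoxybenzyl)oxy]-4,8-dimethylcyclodeca-3,7-dien-1-yl]acetate, via oxanickelacycle 32 (not isolated), via methylzinc alkoxide 33 (not isolated)
Conditions: Ni(cod)2 (30 mol%), 1,3-bis(2,4,6-trimethylphenyl)imidazolium chloride (30 mol%), KOtBu (30 mol%), ZnMe2 (3 equiv), THF, 45 °C, slow addition of 30 to a final 0.002 M; aq. NH4Cl at 0 °C
Reagents that add atoms: none
Why: Proposed new method: zerovalent nickel carrying the small carbene ligand binds the aldehyde and the terminal alkyne of 30 and couples them oxidatively to oxanickelacycle 32, in which C6 is bonded to the unsubstituted alkyne terminus C5; ZnMe2 then passes a methyl group to nickel while zinc takes the alkoxide, and reductive elimination forms C4–C15 with the methyl group and C6 cis, which is the E-geometry of C4=C5. The closest known reaction types are the nickel–carbene-catalysed reductive macrocyclisation of ynals with silanes, which gives endocyclic E-allylic alcohols, and the nickel-catalysed alkylative cyclisation of ynals with organozincs, known for five- and six-membered rings; their combination in a ten-membered ring has no precedent. The ring closes in the endo mode, so both alkyne carbons become ring members and the ten-membered carbocycle results; the exo mode would give a nine-membered ring with an exocyclic alkene and is disfavoured by the small ligand, which lets the aldehyde carbon bond to the less hindered alkyne terminus. The new stereocentre C6 is controlled by C7: in the Felkin–Anh arrangement C8 stands anti to the forming C5–C6 bond (a torsion the ring can adopt), the CH2CO2Me arm lies next to the carbonyl oxygen and C5 approaches past the C7 hydrogen, which gives the 6R carbinol with O6 and C11 syn. The step needs endo regiochemistry, methyl transfer in preference to direct addition of ZnMe2 to the aldehyde, and cyclisation in preference to alkyne oligomerisation. These are secured by the terminal alkyne, by the absence of β-hydrogens in ZnMe2 (which closes the reductive pathway), by the low uncatalysed reactivity of ZnMe2 towards aldehydes, and by slow addition at high dilution; the Z-alkene with its two flanking silyl ethers folds the chain and brings the ends together.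

Step 17
Reactants: 34 methyl [(1S,2R,3E,6R,7Z,9R,10R)-6,9-bis[(tert-butyldimethylsilyl)oxy]-2-hydroxy-10-[(4-methoxybenzyl)oxy]-4,8-dimethylcyclodeca-3,7-dien-1-yl]acetate
Product: 35 (2R,6R,7S,8R,9R)-2,9-bis[(tert-butyldimethylsilyl)oxy]-8-[(4-methoxybenzyl)oxy]germacra-1(10)Z,4E-dien-12,6-olide
Conditions: pyridinium p-toluenesulfonate (cat.), toluene, 50 °C
Reagents that add atoms: none
Why: Five-membered lactonisation of a γ-hydroxy ester with retention at C6 gives the trans-fused lactone. Any lactone already formed in step 16 converges here, and O8 is blocked, so only O6 can close onto C12.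

Step 18
Reactants: 35 (2R,6R,7S,8R,9R)-2,9-bis[(tert-butyldimethylsilyl)oxy]-8-[(4-methoxybenzyl)oxy]germacra-1(10)Z,4E-dien-12,6-olide
Product: 38 (2R,6R,7S,8R,9R)-2,9-bis[(tert-butyldimethylsilyl)oxy]-8-[(4-methoxybenzyl)oxy]germacra-1(10)Z,4E,11(13)-trien-12,6-olide, via Mannich base 36 (not isolated), via ammonium iodide 37 (not isolated)
Conditions: LiN(iPr)2, THF, −78 °C; CH2=NMe2+ I−, −78 to 0 °C; then MeI, MeOH, rt; then aq. NaHCO3, CH2Cl2
Reagents that add atoms: dimethyl(methylidene)ammonium iodide, C=[N+](C)C.[I-]
Why: Aminomethylation of the lactone enolate at C11, quaternisation and base-induced elimination give the exocyclic methylene. It is done now because no other enolisable ester is present yet.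

Step 19
Reactants: 38 (2R,6R,7S,8R,9R)-2,9-bis[(tert-butyldimethylsilyl)oxy]-8-[(4-methoxybenzyl)oxy]germacra-1(10)Z,4E,11(13)-trien-12,6-olide
Product: 39 (2R,6R,7R,8R,9R)-2,9-bis[(tert-butyldimethylsilyl)oxy]-8-hydroxygermacra-1(10)Z,4E,11(13)-trien-12,6-olide
Conditions: DDQ, CH2Cl2–pH 7 buffer, 0 °C
Reagents that add atoms: none
Why: Oxidative cleavage of the PMB ether under near-neutral conditions frees O8 only; silyl ethers, alkenes and the methylene lactone are not affected (the 7R descriptor reflects a priority change, not a change at C7).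

Step 20
Reactants: 39 (2R,6R,7R,8R,9R)-2,9-bis[(tert-butyldimethylsilyl)oxy]-8-hydroxygermacra-1(10)Z,4E,11(13)-trien-12,6-olide; 40 angelic acid
Product: 42 (2R,6R,7S,8R,9R)-8-angeloyloxy-2,9-bis[(tert-butyldimethylsilyl)oxy]germacra-1(10)Z,4E,11(13)-trien-12,6-olide, via mixed anhydride 41 (not isolated)
Conditions: 40, 2,4,6-Cl3C6H2COCl, Et3N, toluene, rt; then 39, toluene, 80 °C
Reagents that add atoms: none
Why: Yamaguchi-type esterification through the mixed anhydride; running it without a nucleophilic pyridine catalyst is the usual way to keep the Z-geometry of the angeloyl group. With O2 and O9 still silylated no acyl migration is possible.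

Step 21
Reactants: 42 (2R,6R,7S,8R,9R)-8-angeloyloxy-2,9-bis[(tert-butyldimethylsilyl)oxy]germacra-1(10)Z,4E,11(13)-trien-12,6-olide
Product: 43 (2R,6R,7S,8R,9R)-8-angeloyloxy-2,9-dihydroxygermacra-1(10)Z,4E,11(13)-trien-12,6-olide
Conditions: HF·pyridine, pyridine, THF, 0 °C to rt
Reagents that add atoms: none
Why: Buffered fluoride removes both silyl ethers without base, so the methylene lactone is not attacked and the angelate does not migrate from O8 to O9.

Step 22
Reactants: 43 (2R,6R,7S,8R,9R)-8-angeloyloxy-2,9-dihydroxygermacra-1(10)Z,4E,11(13)-trien-12,6-olide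
Product: 44 (2R,6R,7S,8R,9R)-2,9-diacetoxy-8-angeloyloxygermacra-1(10)Z,4E,11(13)-trien-12,6-olide (CNP0499619.1)
Conditions: Ac2O, pyridine, 4-(dimethylamino)pyridine (cat.), CH2Cl2, 0 °C
Reagents that add atoms: acetic anhydride, CC(=O)OC(C)=O
Why: Acetylation of the two allylic alcohols is fast at 0 °C and should outrun any acyl migration; it completes the target.

## Compound list

1 | but-2-yn-1-ol | CC#CCO | starting material
2 | sodium cyclic alkenylalanate from trans-hydroalumination of 1 (formed in the flask) | CC1=CCO[Al-]1(OCCOC)OCCOC.[Na+] | intermediate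
3 | (2Z)-3-iodobut-2-en-1-ol | C/C(I)=C/CO | intermediate
4 | (2Z)-3-iodobut-2-enal | C/C(I)=C/C=O | intermediate
5 | allenylboronic acid pinacol ester | C=C=CB1OC(C)(C)C(C)(C)O1 | starting material
6 | pinacol borate ester of 7 (formed in the flask) | C/C(I)=C/[C@H](OB1OC(C)(C)C(C)(C)O1)CC#C | intermediate
7 | (4R,5Z)-6-iodohept-5-en-1-yn-4-ol | C/C(I)=C/[C@H](O)CC#C | intermediate
8 | tert-butyl{[(4R,5Z)-6-iodohept-5-en-1-yn-4-yl]oxy}dimethylsilane | C/C(I)=C/[C@H](O[Si](C)(C)C(C)(C)C)CC#C | intermediate
9 | alkynylmagnesium bromide of 8 (formed in the flask) | C/C(I)=C/[C@H](O[Si](C)(C)C(C)(C)C)CC#C[Mg]Br | intermediate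
10 | tert-butyl{[(4R,5Z)-6-iodo-1-(trimethylsilyl)hept-5-en-1-yn-4-yl]oxy}dimethylsilane | C/C(I)=C/[C@H](O[Si](C)(C)C(C)(C)C)CC#C[Si](C)(C)C | intermediate
11 | diethyl D-tartrate, (2S,3S) | CCOC(=O)[C@@H](O)[C@H](O)C(=O)OCC | starting material
12 | diethyl (4S,5S)-2-(4-methoxyphenyl)-1,3-dioxolane-4,5-dicarboxylate | CCOC(=O)[C@H]1OC(c2ccc(OC)cc2)O[C@@H]1C(=O)OCC | intermediate
13 | [(4R,5R)-2-(4-methoxyphenyl)-1,3-dioxolane-4,5-diyl]dimethanol (formed in the flask) | OC[C@H]1OC(c2ccc(OC)cc2)O[C@@H]1CO | intermediate
14 | (2R,3R)-2-[(4-methoxybenzyl)oxy]butane-1,3,4-triol | OC[C@@H](O)[C@H](OCc1ccc(OC)cc1)CO | intermediate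
15 | (2R)-2-[(4R)-2,2-dimethyl-1,3-dioxolan-4-yl]-2-[(4-methoxybenzyl)oxy]ethan-1-ol | OC[C@@H](OCc1ccc(OC)cc1)[C@H]2COC(C)(C)O2 | intermediate
16 | methyl (triphenylphosphoranylidene)acetate | COC(=O)C=P(c1ccccc1)(c1ccccc1)c1ccccc1 | starting material
17 | (2S)-2-[(4R)-2,2-dimethyl-1,3-dioxolan-4-yl]-2-[(4-methoxybenzyl)oxy]acetaldehyde (formed in the flask) | O=C[C@@H](OCc1ccc(OC)cc1)[C@H]2COC(C)(C)O2 | intermediate
18 | methyl (2E,4R)-4-[(4R)-2,2-dimethyl-1,3-dioxolan-4-yl]-4-[(4-methoxybenzyl)oxy]but-2-enoate | COC(=O)/C=C/[C@@H](OCc1ccc(OC)cc1)[C@H]2COC(C)(C)O2 | intermediate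
19 | vinylmagnesium bromide | C=C[Mg]Br | starting material
20 | trimethylsilyl ketene acetal of 21 (formed in the flask, enol ether geometry not defined) | COC(O[Si](C)(C)C)=C[C@@H](C=C)[C@@H](OCc1ccc(OC)cc1)[C@H]2COC(C)(C)O2 | intermediate
21 | methyl (3S)-3-{(R)-[(4R)-2,2-dimethyl-1,3-dioxolan-4-yl][(4-methoxybenzyl)oxy]methyl}pent-4-enoate | COC(=O)C[C@@H](C=C)[C@@H](OCc1ccc(OC)cc1)[C@H]2COC(C)(C)O2 | intermediate
22 | methyl (3S)-3-{(1R,2R)-2,3-dihydroxy-1-[(4-methoxybenzyl)oxy]propyl}pent-4-enoate (formed in the flask) | COC(=O)C[C@@H](C=C)[C@@H](OCc1ccc(OC)cc1)[C@H](O)CO | intermediate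
23 | methyl (3S)-3-{(1R)-1-[(4-methoxybenzyl)oxy]-2-oxoethyl}pent-4-enoate | COC(=O)C[C@@H](C=C)[C@@H](OCc1ccc(OC)cc1)C=O | intermediate
24 | (Z)-alkenyllithium from 10 (formed in the flask) | [Li]/C(C)=C\[C@H](O[Si](C)(C)C(C)(C)C)CC#C[Si](C)(C)C | intermediate
25 | (Z)-alkenylmagnesium bromide from 24 (formed in the flask) | Br[Mg]/C(C)=C\[C@H](O[Si](C)(C)C(C)(C)C)CC#C[Si](C)(C)C | intermediate
26 | methyl (3S,4R,5R,6Z,8R)-8-[(tert-butyldimethylsilyl)oxy]-3-ethenyl-5-hydroxy-4-[(4-methoxybenzyl)oxy]-6-methyl-11-(trimethylsilyl)undec-6-en-10-ynoate | COC(=O)C[C@@H](C=C)[C@@H](OCc1ccc(OC)cc1)[C@H](O)/C(C)=C\[C@H](O[Si](C)(C)C(C)(C)C)CC#C[Si](C)(C)C | intermediate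
27 | methyl (3S,4R,5R,6Z,8R)-5,8-bis[(tert-butyldimethylsilyl)oxy]-3-ethenyl-4-[(4-methoxybenzyl)oxy]-6-methyl-11-(trimethylsilyl)undec-6-en-10-ynoate | COC(=O)C[C@@H](C=C)[C@@H](OCc1ccc(OC)cc1)[C@H](O[Si](C)(C)C(C)(C)C)/C(C)=C\[C@H](O[Si](C)(C)C(C)(C)C)CC#C[Si](C)(C)C | intermediate
28 | methyl (3S,4R,5R,6Z,8R)-5,8-bis[(tert-butyldimethylsilyl)oxy]-3-ethenyl-4-[(4-methoxybenzyl)oxy]-6-methylundec-6-en-10-ynoate | COC(=O)C[C@@H](C=C)[C@@H](OCc1ccc(OC)cc1)[C@H](O[Si](C)(C)C(C)(C)C)/C(C)=C\[C@H](O[Si](C)(C)C(C)(C)C)CC#C | intermediate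
29 | vicinal diol from osmylation of the vinyl group of 28 (formed in the flask, new carbinol centre not defined) | COC(=O)C[C@@H](C(O)CO)[C@@H](OCc1ccc(OC)cc1)[C@H](O[Si](C)(C)C(C)(C)C)/C(C)=C\[C@H](O[Si](C)(C)C(C)(C)C)CC#C | intermediate
30 | methyl (3R,4R,5R,6Z,8R)-5,8-bis[(tert-butyldimethylsilyl)oxy]-3-formyl-4-[(4-methoxybenzyl)oxy]-6-methylundec-6-en-10-ynoate (ynal, precursor of the key step) | COC(=O)C[C@@H](C=O)[C@@H](OCc1ccc(OC)cc1)[C@H](O[Si](C)(C)C(C)(C)C)/C(C)=C\[C@H](O[Si](C)(C)C(C)(C)C)CC#C | intermediate
31 | dimethylzinc | C[Zn]C | starting material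
32 | oxanickelacyclopentene fused to the closed ten-membered ring, nickel bonded to O6 and C4 (formed in the flask, carbene ligand on nickel not drawn) | O1[Ni]/C2=C\[C@@H]1[C@H](CC(=O)OC)[C@@H](OCc3ccc(OC)cc3)[C@H](O[Si](C)(C)C(C)(C)C)/C(C)=C\[C@H](O[Si](C)(C)C(C)(C)C)C2 | intermediate
33 | methylzinc alkoxide of 34 (formed in the flask) | C[Zn]O[C@@H]1/C=C(\C)C[C@@H](O[Si](C)(C)C(C)(C)C)/C=C(/C)[C@@H](O[Si](C)(C)C(C)(C)C)[C@H](OCc2ccc(OC)cc2)[C@H]1CC(=O)OC | intermediate
34 | methyl [(1S,2R,3E,6R,7Z,9R,10R)-6,9-bis[(tert-butyldimethylsilyl)oxy]-2-hydroxy-10-[(4-methoxybenzyl)oxy]-4,8-dimethylcyclodeca-3,7-dien-1-yl]acetate (product of the key step) | O[C@@H]1/C=C(\C)C[C@@H](O[Si](C)(C)C(C)(C)C)/C=C(/C)[C@@H](O[Si](C)(C)C(C)(C)C)[C@H](OCc2ccc(OC)cc2)[C@H]1CC(=O)OC | intermediate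
35 | (2R,6R,7S,8R,9R)-2,9-bis[(tert-butyldimethylsilyl)oxy]-8-[(4-methoxybenzyl)oxy]germacra-1(10)Z,4E-dien-12,6-olide | O=C1O[C@@H]2/C=C(\C)C[C@@H](O[Si](C)(C)C(C)(C)C)/C=C(/C)[C@@H](O[Si](C)(C)C(C)(C)C)[C@H](OCc3ccc(OC)cc3)[C@H]2C1 | intermediate
36 | 11-(dimethylaminomethyl) derivative of 35 (formed in the flask, C11 not defined) | O=C1O[C@@H]2/C=C(\C)C[C@@H](O[Si](C)(C)C(C)(C)C)/C=C(/C)[C@@H](O[Si](C)(C)C(C)(C)C)[C@H](OCc3ccc(OC)cc3)[C@H]2C1CN(C)C | intermediate
37 | trimethylammonium iodide from 36 (formed in the flask) | O=C1O[C@@H]2/C=C(\C)C[C@@H](O[Si](C)(C)C(C)(C)C)/C=C(/C)[C@@H](O[Si](C)(C)C(C)(C)C)[C@H](OCc3ccc(OC)cc3)[C@H]2C1C[N+](C)(C)C.[I-] | intermediate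
38 | (2R,6R,7S,8R,9R)-2,9-bis[(tert-butyldimethylsilyl)oxy]-8-[(4-methoxybenzyl)oxy]germacra-1(10)Z,4E,11(13)-trien-12,6-olide | C=C1C(=O)O[C@@H]2/C=C(\C)C[C@@H](O[Si](C)(C)C(C)(C)C)/C=C(/C)[C@@H](O[Si](C)(C)C(C)(C)C)[C@H](OCc3ccc(OC)cc3)[C@@H]12 | intermediate
39 | (2R,6R,7R,8R,9R)-2,9-bis[(tert-butyldimethylsilyl)oxy]-8-hydroxygermacra-1(10)Z,4E,11(13)-trien-12,6-olide | C=C1C(=O)O[C@@H]2/C=C(\C)C[C@@H](O[Si](C)(C)C(C)(C)C)/C=C(/C)[C@@H](O[Si](C)(C)C(C)(C)C)[C@H](O)[C@@H]12 | intermediate
40 | angelic acid, (2Z)-2-methylbut-2-enoic acid | C/C=C(/C)C(=O)O | starting material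
41 | angelic 2,4,6-trichlorobenzoic anhydride (formed in the flask) | C/C=C(/C)C(=O)OC(=O)c1c(Cl)cc(Cl)cc1Cl | intermediate
42 | (2R,6R,7S,8R,9R)-8-angeloyloxy-2,9-bis[(tert-butyldimethylsilyl)oxy]germacra-1(10)Z,4E,11(13)-trien-12,6-olide | C=C1C(=O)O[C@@H]2/C=C(\C)C[C@@H](O[Si](C)(C)C(C)(C)C)/C=C(/C)[C@@H](O[Si](C)(C)C(C)(C)C)[C@H](OC(=O)/C(C)=C\C)[C@@H]12 | intermediate
43 | (2R,6R,7S,8R,9R)-8-angeloyloxy-2,9-dihydroxygermacra-1(10)Z,4E,11(13)-trien-12,6-olide | C=C1C(=O)O[C@@H]2/C=C(\C)C[C@@H](O)/C=C(/C)[C@@H](O)[C@H](OC(=O)/C(C)=C\C)[C@@H]12 | intermediate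
44 | (2R,6R,7S,8R,9R)-2,9-diacetoxy-8-angeloyloxygermacra-1(10)Z,4E,11(13)-trien-12,6-olide, CNP0499619.1 | C=C1C(=O)O[C@@H]2/C=C(\C)C[C@@H](OC(C)=O)/C=C(/C)[C@@H](OC(C)=O)[C@H](OC(=O)/C(C)=C\C)[C@@H]12 | target

## Step count and least certain steps

Total: 22 steps. Longest linear sequence: 17 steps (steps 6–22, from diethyl D-tartrate 11). The iodide branch (steps 1–5) joins at step 12.

**Step 16 (key step).** The most likely failure is that the ring does not close productively. Ten-membered ring formation is slow, so oligomerisation of the terminal alkyne on nickel, direct methyl addition of ZnMe2 to the aldehyde, or closure in the exo mode can overtake the intended coupling, and the alkylative variant has never been run as a macrocyclisation. Fallback by known chemistry: a Nozaki–Hiyama–Kishi closure of the same C5–C6 bond. It sets out from 28. Zirconium-catalysed carboalumination (AlMe3, Cp2ZrCl2, CH2Cl2; then iodine) adds methyl and aluminium syn across the alkyne and gives the E-iodoalkene F1, with the methyl group on C4 cis to iodine. Lemieux–Johnson cleavage of the vinyl group as in step 15 gives the iodo aldehyde F2. CrCl2 with catalytic NiCl2 in DMSO–THF at high dilution then closes the ring with retention of the alkene geometry and returns to the route at 34.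

**Step 17.** Lactonisation gives the trans-lactone only if step 16 has delivered the 6R carbinol. Facial selection in the ring closure may be governed by the conformation of the forming ring and not by the Felkin–Anh preference, and then the 6S epimer would result. Fallback: it sets out from 30, whose cyclisation then gives the 6-epimeric hydroxy ester F3. Saponification (LiOH, THF–H2O) gives the hydroxy acid F4, and Mitsunobu lactonisation (PPh3, diisopropyl azodicarboxylate, toluene) closes O12 onto C6 with inversion. The route is rejoined at 35.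

**Step 15.** Two things may go wrong: osmylation of the trisubstituted alkene in competition with the vinyl group (electron-rich alkenes are intrinsically faster, and only sterics and the allylic oxygens hold this one back), and lactonisation of the intermediate diol onto the ester before cleavage. Fallback: cleave the vinyl group before the second alkene exists and carry C6 and C12 together as a lactone. It sets out from 21. Ozonolysis with NaBH4 work-up gives the γ-lactone F5. H5IO6 as in step 11 gives the lactone aldehyde F6. Addition of 25 as in step 12 gives alcohol F7, silylation as in step 13 gives F8, and K2CO3 in MeOH gives the terminal alkyne F9. LiOH followed by MeI on the carboxylate salt gives the hydroxy ester F10, which is oxidised at once with Dess–Martin periodinane and returns to the route at 30.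

**Step 12.** Facial selectivity may be poor if the magnesium chelate is incomplete, and the alkenyllithium 24 may suffer oxygen-to-carbon silyl migration before it is trapped (the lithium is cis to the silyloxy carbon). Fallback: it sets out from 8 and 23 and needs neither the alkyne silyl group nor an organolithium. Nozaki–Hiyama–Kishi coupling (CrCl2, NiCl2 cat., DMSO) gives the alcohols F11 as a mixture at C9. Dess–Martin oxidation gives the Z-enone F12. Felkin–Anh-controlled reduction with the bulky, non-chelating KBH(sBu)3 at −78 °C places the hydride anti to the O8 ether and gives the 8,9-syn alcohol F13. Silylation as in step 13 then returns to the route at 28.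

**Step 3.** The β-iodoenal may isomerise from Z to E under the acid catalyst, or the enantioselectivity may be insufficient for this unusual substrate. Fallback: it sets out from 4. Barbier propargylation (propargyl bromide, Zn, THF) gives the racemic alcohol F14. Lipase-catalysed acetylation (Pseudomonas cepacia lipase, vinyl acetate) should, by the usual size rule for secondary alcohols, acylate the R-enantiomer and give acetate F15. Methanolysis (K2CO3, MeOH) returns to the route at 7.

**Step 20.** The angeloyl group may isomerise to the tigloyl group during activation or acyl transfer, or the hindered C8 hydroxyl may not be acylated. Fallback: build the Z-alkene of the ester on the molecule. It sets out from 39. Esterification with 2-[bis(2,2,2-trifluoroethoxy)phosphoryl]propanoic acid (dicyclohexylcarbodiimide, 4-(dimethylamino)pyridine) gives phosphonate F16. Still–Gennari olefination with acetaldehyde (KN(SiMe3)2, 18-crown-6, THF, −78 °C) gives the Z-configured 2-methylbut-2-enoate and returns to the route at 42.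

## Further compounds

F1 | step 16 | (E)-iodoalkene from carboalumination–iodination of 28 | COC(=O)C[C@@H](C=C)[C@@H](OCc1ccc(OC)cc1)[C@H](O[Si](C)(C)C(C)(C)C)/C(C)=C\[C@H](O[Si](C)(C)C(C)(C)C)C/C(C)=C/I
F2 | step 16 | iodo aldehyde from cleavage of the vinyl group of F1 | COC(=O)C[C@@H](C=O)[C@@H](OCc1ccc(OC)cc1)[C@H](O[Si](C)(C)C(C)(C)C)/C(C)=C\[C@H](O[Si](C)(C)C(C)(C)C)C/C(C)=C/I
F3 | step 17 | 6S epimer of 34 | O[C@H]1/C=C(\C)C[C@@H](O[Si](C)(C)C(C)(C)C)/C=C(/C)[C@@H](O[Si](C)(C)C(C)(C)C)[C@H](OCc2ccc(OC)cc2)[C@H]1CC(=O)OC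
F4 | step 17 | hydroxy acid from F3 | O[C@H]1/C=C(\C)C[C@@H](O[Si](C)(C)C(C)(C)C)/C=C(/C)[C@@H](O[Si](C)(C)C(C)(C)C)[C@H](OCc2ccc(OC)cc2)[C@H]1CC(=O)O
F5 | step 15 | γ-lactone (O6–C12) from ozonolysis and reduction of 21 | O=C1C[C@@H](CO1)[C@@H](OCc2ccc(OC)cc2)[C@H]3COC(C)(C)O3
F6 | step 15 | lactone aldehyde from F5 | O=C1C[C@@H](CO1)[C@@H](OCc2ccc(OC)cc2)C=O
F7 | step 15 | lactone analogue of 26 | O=C1C[C@@H](CO1)[C@@H](OCc2ccc(OC)cc2)[C@H](O)/C(C)=C\[C@H](O[Si](C)(C)C(C)(C)C)CC#C[Si](C)(C)C
F8 | step 15 | lactone analogue of 27 | O=C1C[C@@H](CO1)[C@@H](OCc2ccc(OC)cc2)[C@H](O[Si](C)(C)C(C)(C)C)/C(C)=C\[C@H](O[Si](C)(C)C(C)(C)C)CC#C[Si](C)(C)C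
F9 | step 15 | lactone with terminal alkyne from F8 | O=C1C[C@@H](CO1)[C@@H](OCc2ccc(OC)cc2)[C@H](O[Si](C)(C)C(C)(C)C)/C(C)=C\[C@H](O[Si](C)(C)C(C)(C)C)CC#C
F10 | step 15 | C6 hydroxy methyl ester from opening of F9 | COC(=O)C[C@@H](CO)[C@@H](OCc1ccc(OC)cc1)[C@H](O[Si](C)(C)C(C)(C)C)/C(C)=C\[C@H](O[Si](C)(C)C(C)(C)C)CC#C
F11 | step 12 | coupling product of 8 and 23, mixture at C9 | COC(=O)C[C@@H](C=C)[C@@H](OCc1ccc(OC)cc1)C(O)/C(C)=C\[C@H](O[Si](C)(C)C(C)(C)C)CC#C
F12 | step 12 | Z-enone from oxidation of F11 | COC(=O)C[C@@H](C=C)[C@@H](OCc1ccc(OC)cc1)C(=O)/C(C)=C\[C@H](O[Si](C)(C)C(C)(C)C)CC#C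
F13 | step 12 | 8,9-syn alcohol from reduction of F12 | COC(=O)C[C@@H](C=C)[C@@H](OCc1ccc(OC)cc1)[C@H](O)/C(C)=C\[C@H](O[Si](C)(C)C(C)(C)C)CC#C
F14 | step 3 | racemic (5Z)-6-iodohept-5-en-1-yn-4-ol | C/C(I)=C/C(O)CC#C
F15 | step 3 | (4R,5Z)-6-iodohept-5-en-1-yn-4-yl acetate | C/C(I)=C/[C@H](OC(C)=O)CC#C
F16 | step 20 | 8-O-{2-[bis(2,2,2-trifluoroethoxy)phosphoryl]propanoyl} derivative of 39 | C=C1C(=O)O[C@@H]2/C=C(\C)C[C@@H](O[Si](C)(C)C(C)(C)C)/C=C(/C)[C@@H](O[Si](C)(C)C(C)(C)C)[C@H](OC(=O)C(C)P(=O)(OCC(F)(F)F)OCC(F)(F)F)[C@@H]12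
A1 | alternative 1 | 13-membered cyclic α-allyloxy enone, C7=C11 drawn E | O=C1COC/C(COCc2ccc(OC)cc2)=C/[C@H](O[Si](C)(C)C(C)(C)C)/C=C(\C)C[C@@H](O[Si](CC)(CC)CC)/C=C\1C
A2 | alternative 1 | ten-membered 8-hydroxy dien-9-one with the C11(=C13)–C12 arm on C7 | CC(C)(C)[Si](C)(C)O[C@@H]1/C=C(\C)C[C@@H](O[Si](CC)(CC)CC)/C=C(/C)C(=O)[C@H](O)[C@H]1C(=C)COCc1ccc(OC)cc1
A3 | alternative 2 | acyclic Z-alkenyl iodide with C9 aldehyde and methylene lactone | C=C1C(=O)O[C@H](/C=C(\C)C[C@@H](OC(C)=O)/C=C(/C)I)[C@H]1[C@@H](OCc2ccc(OC)cc2)C=O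
A4 | alternative 2 | 9-hydroxy germacranolide with O8 as PMB ether | C=C1C(=O)O[C@@H]2/C=C(\C)C[C@@H](OC(C)=O)/C=C(/C)[C@@H](O)[C@H](OCc3ccc(OC)cc3)[C@@H]12
A5 | alternative 3 | trans-decalin with tertiary C9 alcohol and equatorial C5 mesylate | COc1ccc(CO[C@@H]2[C@@H](OS(C)(=O)=O)[C@]3(C)C[C@@H](O[Si](C)(C)C(C)(C)C)C=C(C)[C@@]3(O)[C@H](OCOC)[C@H]2CCO[Si](C(C)C)(C(C)C)C(C)C)cc1
A6 | alternative 3 | ten-membered dienone with C2, C6, C7 and C8 set | COc1ccc(CO[C@@H]2/C=C(\C)C[C@@H](O[Si](C)(C)C(C)(C)C)/C=C(/C)C(=O)[C@H](OCOC)[C@H]2CCO[Si](C(C)C)(C(C)C)C(C)C)cc1
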